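## Retrosynthetic overview
1. Building blocks: 1,1-dimethoxyethene 1 and acetyl chloride 2 give acylketene acetal 3, then 1,1-dimethoxy-3-silyloxybutadiene 4. The aryl part is 2,3,4-trimethoxybenzaldehyde 5.
2. Key disconnection: rings C and A are both cut back, in one flask, to 5 plus two molecules of the same C4 diene 4. The first copy supplies C3–C4–C4a–C8a and the second supplies C8–C7–C6–C5.
3. Ring order: ring C forms first (6 → 7). The C2–C3 bond comes from an asymmetric vinylogous aldol that sets C2, followed by O1–C8a closure. Ring A forms second (→ 8 → 9) by C8–C8a then C4a–C5 bond formation, and it aromatises by loss of two methoxy groups.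
4. Last disconnection: 7-O–CH3 (9 → target 10), made under neutral conditions so that C2 never meets base.

Assumption: flavanone numbering (O1, C2, C3, C4, C4a, C5–C8, C8a) is used for all intermediates, and the stereocentre in the target SMILES is C2 = S.

## Route

Step 1
Reactants: 1 1,1-dimethoxyethene (ketene dimethyl acetal); 2 acetyl chloride
Product: 3 4,4-dimethoxybut-3-en-2-one (acetylketene dimethyl acetal)
Conditions: pyridine (1.1 equiv), CH2Cl2, 0 °C → rt; filter, distil (no water)
Reagents that add atoms: none
Why: C-acylation of a ketene acetal by an acid chloride, in which the nucleophilic CH2 attacks the acylpyridinium and pyridine removes the very acidic α-H of the dialkoxycarbenium intermediate faster than chloride can demethylate it; no stereocentre is formed.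

Step 2
Reactants: 3 4,4-dimethoxybut-3-en-2-one
Product: 4 1,1-dimethoxy-3-(trimethylsilyloxy)buta-1,3-diene
Conditions: TMSCl, Et3N, ZnCl2 (cat.), toluene, 40 °C; filter, distil
Reagents that add atoms: chlorotrimethylsilane, C[Si](C)(C)Cl
Why: Danishefsky-type enol silylation of a β-alkoxy enone, regiospecific because the CH3 group is the only enolisable position; no stereocentre is formed.

Step 3
Reactants: 5 2,3,4-trimethoxybenzaldehyde; 4 1,1-dimethoxy-3-(trimethylsilyloxy)buta-1,3-diene (two portions, 2.6 equiv in total)
Product: 9 (S)-7-hydroxy-5-methoxy-2-(2,3,4-trimethoxyphenyl)chroman-4-one, via silyl aldol adduct 6 (not isolated), via 6-methoxydihydropyranone 7 (not isolated), via 7-O-TMS flavanone 8 (not isolated)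
Conditions: (S)-BINOL (10 mol %), Ti(OiPr)4 (10 mol %), 4 Å MS, 4 (1.1 equiv), Et2O, −20 °C; then CH2Cl2, DTBMP (3 equiv), TMSOTf (3 equiv), −78 °C; then 4 (1.5 equiv, slow addition), −78 → −20 °C; aq NaHCO3, then citric acid/wet MeOH, rt
Reagents that add atoms: none
Why: Proposed new method: the ambiphilic diene 4 is used twice; first a Ti–BINOL vinylogous Mukaiyama aldol (stepwise hetero-Diels–Alder) of its CH2 terminus on the Si face of 5 sets C2 as S (closest known types: Ti–BINOL aldol of Chan's diene, where the (S)-ligand exposes the Si face of ArCHO, and asymmetric hetero-Diels–Alder of Brassard-type dienes), then TMSOTf closes O1 onto the ketene-acetal carbon without touching the C2–O bond to give vinylogous carbonate 7, whose O-silylated dihydropyrylium form accepts the second diene at C8a (Mukaiyama–Michael, as known for silyloxypyrylium salts of chromones and dihydropyranones), and the resulting enol silane C4a closes onto the dimethoxycarbenium C5, which amounts to a stepwise Danishefsky–Brassard [4+2] benzannulation in which loss of the C8a methoxy and one C5 methoxy group aromatises ring A and leaves 5-OMe and 7-OSiMe3 regiospecifically, while DTBMP keeps the medium free of TfOH.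

Step 4
Reactants: 9 (S)-7-hydroxy-5-methoxy-2-(2,3,4-trimethoxyphenyl)chroman-4-one
Product: 10 (S)-5,7-dimethoxy-2-(2,3,4-trimethoxyphenyl)chroman-4-one (target)
Conditions: MeOH (3 equiv), PPh3, DIAD, THF, 0 °C → rt
Reagents that add atoms: methanol, CO
Why: Mitsunobu etherification of the only OH, the acidic 7-phenol (a vinylogous acid), under essentially neutral conditions, so C3 is not enolised, the retro-oxa-Michael racemisation path stays closed and C2 remains S.

## Compound list
1 | 1,1-dimethoxyethene | C=C(OC)OC | starting material
2 | acetyl chloride | CC(=O)Cl | starting material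
3 | 4,4-dimethoxybut-3-en-2-one | CC(=O)C=C(OC)OC | intermediate
4 | 1,1-dimethoxy-3-(trimethylsilyloxy)buta-1,3-diene | C=C(O[Si](C)(C)C)C=C(OC)OC | intermediate
5 | 2,3,4-trimethoxybenzaldehyde | COc1ccc(C=O)c(OC)c1OC | starting material
6 | (S)-1,1-dimethoxy-5-(2,3,4-trimethoxyphenyl)-5-(trimethylsilyloxy)pent-1-en-3-one | COC(OC)=CC(=O)C[C@H](O[Si](C)(C)C)c1ccc(OC)c(OC)c1OC | intermediate (not isolated)
7 | (S)-6-methoxy-2-(2,3,4-trimethoxyphenyl)-2,3-dihydro-4H-pyran-4-one | COC1=CC(=O)C[C@@H](c2ccc(OC)c(OC)c2OC)O1 | intermediate (not isolated)
8 | (S)-5-methoxy-7-(trimethylsilyloxy)-2-(2,3,4-trimethoxyphenyl)chroman-4-one | COc1cc(O[Si](C)(C)C)cc2c1C(=O)C[C@@H](c1ccc(OC)c(OC)c1OC)O2 | intermediate (not isolated)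
9 | (S)-7-hydroxy-5-methoxy-2-(2,3,4-trimethoxyphenyl)chroman-4-one | COc1cc(O)cc2c1C(=O)C[C@@H](c1ccc(OC)c(OC)c1OC)O2 | intermediate
10 | (S)-5,7-dimethoxy-2-(2,3,4-trimethoxyphenyl)chroman-4-one | COc1cc(OC)c2c(c1)O[C@H](c1ccc(OC)c(OC)c1OC)CC2=O | target

Total step count: 4. Longest linear sequence: 4 (1/2 → 3 → 4 → 9 → 10).

## Steps most likely to fail

**Step 3 (highest risk).**
- Failure modes:
  - The second diene may attack silylated 7 at C4 (1,2-addition) instead of C8a.
  - The C8a–O1 bond may cleave instead of C8a–OMe.
  - C3 deprotonation may be followed by electrocyclic ring opening.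
  - The electron-rich benzylic C2–O bond may ionise and erode the ee.
- Fallback approach: build the two rings one at a time and use a halogen, not the C8a methoxy group, as the traceless leaving group.
- It sets out from 5. A Ti–(S)-BINOL hetero-Diels–Alder reaction with commercial Danishefsky diene and a TFA work-up gives (S)-2-(2,3,4-trimethoxyphenyl)-2,3-dihydro-4H-pyran-4-one F1.
- Iodine/pyridine α-iodination leaves the trimethoxyarene untouched and gives (S)-5-iodo-2-(2,3,4-trimethoxyphenyl)-2,3-dihydro-4H-pyran-4-one F2.
- A thermal Diels–Alder reaction of this alkyne-equivalent dienophile with diene 4 follows (toluene, 60–80 °C, 2,6-lutidine as acid scavenger). The CH2 terminus of 4 bonds to the β-carbon C8a.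
- Loss of HI and methanol gives 8. The fallback comes back to the route at 8, and the usual work-up then gives 9.

**Step 1.**
- Failure modes: chloride may demethylate the intermediate to methyl acetoacetate, diacylation may occur, and 3 is sensitive to hydrolysis.
- Fallback approach: make the same C4 skeleton by Friedel–Crafts-type acylation of a chloroalkene, then introduce the oxygens by substitution.
- It sets out from 2. AlCl3-mediated addition to 1,1-dichloroethene gives 4,4,4-trichlorobutan-2-one F3.
- F3 loses HCl on distillation to give 4,4-dichlorobut-3-en-2-one F4.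
- Double addition–elimination with NaOMe in MeOH at 0 °C comes back to the route at 3.

**Step 4.**
- Failure modes: the reaction may be sluggish, or the ee of the finished flavanone may erode during handling.
- Fallback approach: avoid any late O-methylation by delivering the 7-OMe with the diene.
- It sets out from 3. O-methylation of its potassium enolate (KHMDS, THF/DMPU, −78 °C, MeOTf) gives 1,1,3-trimethoxybuta-1,3-diene F5.
- F5 replaces the second portion of 4 in the flask of step 3. It annulates in-flask 7 under the same TMSOTf/DTBMP regime.
- This comes back to the route directly at 10.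

## Further compounds
F1 | step 3 | (S)-2-(2,3,4-trimethoxyphenyl)-2,3-dihydro-4H-pyran-4-one | O=C1C=CO[C@H](c2ccc(OC)c(OC)c2OC)C1
F2 | step 3 | (S)-5-iodo-2-(2,3,4-trimethoxyphenyl)-2,3-dihydro-4H-pyran-4-one | O=C1C(I)=CO[C@H](c2ccc(OC)c(OC)c2OC)C1
F3 | step 1 | 4,4,4-trichlorobutan-2-one | CC(=O)CC(Cl)(Cl)Cl
F4 | step 1 | 4,4-dichlorobut-3-en-2-one | CC(=O)C=C(Cl)Cl
F5 | step 4 | 1,1,3-trimethoxybuta-1,3-diene | C=C(OC)C=C(OC)OC
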